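The ratio that matters in this flask is ρ, the amount of left-handed product over the amount of right-handed product. The excess asked for is ρ less one, over ρ plus one. If each mirror-image substrate is turned by the single-handed partner, ρ starts at the ratio of the two rate constants, the selectivity factor, and it stays there while the two substrates stand equal.

| flask | left-handed substrate | right-handed substrate | gas | remark | time |
|---|---|---|---|---|---|
| green | 0.15 M | 0.15 M | 98 mM (held) | run made earlier |  |
| amber | 0.22 M | 0.22 M | 98 mM (held) | run made earlier |  |
| flask | 0.30 M | 0.30 M | 98 mM (held) |  | 1.0 h |

| run | time / min | left-handed product / % | right-handed product / % |
|---|---|---|---|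
| green | 3.00 | 3 | 0 |
| green | 5.00 | 4 | 2 |
| green | 8.00 | 4 | 0 |
| green | 12.0 | 8 | 3 |
| green | 20.0 | 13 | 6 |
| green | 40.0 | 25 | 5 |
| amber | 6.00 | 5 | 0 |
| amber | 12.0 | 6 | 1 |
| amber | 20.0 | 14 | 0 |
| amber | 25.0 | 18 | 1 |
| amber | 30.0 | 17 | 0 |
| amber | 40.0 | 27 | 1 |

(readings scatter by 2 percentage points)

- left-handed product and right-handed product together, in percent of the left-handed substrate and right-handed substrate charged together, at 1.0 h
- excess of left-handed product over right-handed product in the product at 1.0 h
- whether the exchange between left-handed substrate and right-handed substrate keeps pace with the reaction: how far the product's excess at 1.0 h gets from its value without exchange to its value with instant exchange (above 80 % keeps pace, below 20 % hardly takes part, else lags behind)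

- partner is single-handed; left-handed substrate and right-handed substrate are mirror images of each other, charged as a racemate, each of them at the stated concentration
- the analysis behind the earlier runs scatters by 2 percentage points, standard deviation
- at the start none of the gas is in solution
- an excess is the difference of the two amounts in percent of their sum
- an excess is below zero if the other one leads
- the handed part of partner does not stay in what it makes, so the products of the two hands are mirror images too

The right-handed readings run from 0 % to 6 % against a scatter of 2 percentage points, so ρ is best read from sums. The left-handed readings of the green and amber runs add up to 144 % and the right-handed ones to 19.0 %. Their quotient is a reading of the mean product ratio along those curves, ρ = 7.58. The right-handed sum carries a scatter of 6.9 points, so one standard deviation either way puts this reading of ρ between 5.55 and 11.9, which is an excess between 69.5 % and 84.5 %.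

Replacing the curve by this mean errs on one side unless exchange restores the substrates. At the last amber reading, the ratio of left-handed to right-handed substrate, reckoned from the products, has fallen to about half, and the new flask runs longer than the readings do. This reckoning therefore expects the flask's excess to come out somewhat below 76.7 %, an estimate that carries the scatter above and stands lower than the forecast's excess.

The forecast gives 38 % of product, an excess of 80 %, and exchange that lags behind, with the caution: “This is a tentative call; the data barely discriminate.”

The flask gives 31.3 % of product and an excess of 71.5 %. Exchange hardly takes part, getting 4.8 % of the way.

    partner + left-handed substrate → left-handed product (k = 0.920 M⁻¹ min⁻¹)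
    partner + right-handed substrate → right-handed product (k = 0.110 M⁻¹ min⁻¹)
    left-handed substrate ⇌ achiral form (K = 0.310, k = 0.0130 min⁻¹)
    right-handed substrate ⇌ achiral form (K = 0.310, k = 0.0130 min⁻¹)
    achiral form → waste (k = 0.0290 min⁻¹)
    gas ⇌ partner, rate k6*(csat - [partner]) (kL = 0.0450 min⁻¹)
    achiral form → side product (k = 0.0280 min⁻¹)

At 0.472 h, the flask uses partner 6.3 times as fast for left-handed product as for right-handed product, less than the rate-constant ratio of 8.36, and as a mean ρ this gives an excess of 72.6 %. The flask's product ratio is 6.01 at 1.00 h, and at 10.0 h it is 2.65.

(The numbers in the tables were computed for substances that don't exist.)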